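The plan cuts C3–C15, the bond between the two adjacent quaternary carbons. The target shows C15–C3–C11=C10 where rings A, B and C meet. C16 lies one reduction below a carboxylic acid, and the C7–C8–C9 bridge of ring C joins C15 to C10. Together these features are the signature of a lactone enolate Claisen rearrangement. In one operation the silyl ketene acetal forms C3–C15, moves the alkene from C3=C11 to C10=C11, closes ring C as the lactone opens, and sets C3 and C15. The precursor is a seven-membered spirolactone on the ring A/B bicyclo[3.3.0]octene. It has the ring oxygen on C10 (face opposite H12), carbonyl C16, allyl on C15 and silyloxymethyl on C7.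

Key step: step 22

Remarks on the chemistry
- **Numbering:** C1–C22 follow the target SMILES from the ester-bearing CH. C1′ is the side-arm carbon on C1. PMB = 4-methoxybenzyl, TBS = tert-butyldimethylsilyl, Ns = 2-nitrobenzenesulfonyl.
- **Stereochemical check:** C1, C7 and C12 are carried unchanged from 43 to 46 to 68. The C10–O bond of 43, anti to H12, maps onto the C3–C15 bond of 46.
- **Side arms:** both arms (C1′ and C4) carry PMB because they are unmasked and oxidised together. Benzyl is kept for C16.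
- **Lactone:** it is closed from the α-unbranched acid and allylated afterwards, since enolisation erases C15. Compound 43 is used as its C15 epimer mixture.
- **C19/C20:** these come from a syn aldol, so no alkene is cleaved beside C10=C11 and C22 is never an epimerisable aldehyde.
- **Acetate:** it is introduced after N5 is acylated, so no O-to-N acetyl shift can occur.
- **Transient centres:** the new centres in 17, 20 and 36 are mixtures and are destroyed in the same flask.

Step 1
Reactants: 1 4-methoxybenzyl alcohol; 2 3-bromo-2-(bromomethyl)prop-1-ene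
Product: 3 1-({[2-(bromomethyl)prop-2-en-1-yl]oxy}methyl)-4-methoxybenzene
Conditions: NaH, THF, 0 °C; 2 (3 equiv), rt
Reagents that add atoms: none
Why: Williamson etherification with an excess of the symmetrical allylic dibromide should stop at monosubstitution and leaves one allylic bromide as the C2 terminus of the C2–C3–C4 unit.

Step 2
Reactants: 4 cyclopent-2-en-1-one; 5 dimethyl malonate
Product: 6 dimethyl 2-[(1S)-3-oxocyclopentyl]propanedioate
Conditions: NaGa[(S)-BINOLate]2 (10 mol %; from GaCl3, (S)-BINOL, NaOtBu), NaOtBu (7 mol %), THF, rt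
Reagents that add atoms: none
Why: Catalytic asymmetric Michael addition in which the heterobimetallic binaphthoxide binds enone and malonate together, so the (S)-ligand should direct attack to one face of C12 and set it as (S).

Step 3
Reactants: 6 dimethyl 2-[(1S)-3-oxocyclopentyl]propanedioate
Product: 8 [(1S)-3-oxocyclopentyl]acetic acid, via malonic acid 7 (not isolated)
Conditions: 6 M HCl, reflux
Reagents that add atoms: water, O
Why: Acid ester hydrolysis followed by thermal decarboxylation of the malonic acid is routine and leaves C12, which bears no acidic hydrogen, untouched.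

Step 4
Reactants: 8 [(1S)-3-oxocyclopentyl]acetic acid; 9 (4R)-4-benzyl-1,3-oxazolidin-2-one
Product: 11 (4R)-4-benzyl-3-{[(1S)-3-oxocyclopentyl]acetyl}-1,3-oxazolidin-2-one, via mixed pivalic anhydride 10 (not isolated)
Conditions: t-BuCOCl, Et3N, THF, −20 °C; then LiCl, 9, rt
Reagents that add atoms: none
Why: Mixed-anhydride N-acylation under LiCl/Et3N conditions needs no strong base, so the free ketone is tolerated.

Step 5
Reactants: 11 (4R)-4-benzyl-3-{[(1S)-3-oxocyclopentyl]acetyl}-1,3-oxazolidin-2-one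
Product: 12 (4R)-4-benzyl-3-{[(7S)-1,4-dioxaspiro[4.4]nonan-7-yl]acetyl}-1,3-oxazolidin-2-one
Conditions: (Me3SiOCH2)2, Me3SiOTf (cat.), CH2Cl2, −78 to −20 °C
Reagents that add atoms: 1,2-bis(trimethylsilyloxy)ethane, C[Si](C)(C)OCCO[Si](C)(C)C
Why: Noyori ketalisation masks the C10 ketone against the enolate, hydride and alkoxide steps that follow, and its aprotic conditions do not solvolyse the imide.

Step 6
Reactants: 12 (4R)-4-benzyl-3-{[(7S)-1,4-dioxaspiro[4.4]nonan-7-yl]acetyl}-1,3-oxazolidin-2-one; 3 1-({[2-(bromomethyl)prop-2-en-1-yl]oxy}methyl)-4-methoxybenzene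
Product: 14 (4R)-4-benzyl-3-[(2R)-2-[(7S)-1,4-dioxaspiro[4.4]nonan-7-yl]-4-{[(4-methoxybenzyl)oxy]methyl}pent-4-enoyl]-1,3-oxazolidin-2-one, via sodium Z-enolate 13 (not isolated)
Conditions: NaN(SiMe3)2, THF, −78 °C; then 3, −78 to −40 °C
Reagents that add atoms: none
Why: Evans alkylation, in which the chelated Z-enolate is attacked by the allylic bromide on the face away from the benzyl group of the (R)-auxiliary, sets C1 as (R) so that H1 and H12 become cis in ring A.

Step 7
Reactants: 14 alkylated imide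
Product: 15 (2R)-2-[(7S)-1,4-dioxaspiro[4.4]nonan-7-yl]-4-{[(4-methoxybenzyl)oxy]methyl}pent-4-en-1-ol
Conditions: LiBH4, H2O (1 equiv), Et2O, 0 °C
Reagents that add atoms: none
Why: Reductive removal of the auxiliary by LiBH4 takes the exocyclic imide carbonyl to the C1′ alcohol without enolisation, so C1 is kept.

Step 8
Reactants: 15 C1′ alcohol
Product: 16 (7S)-7-[(2R)-1-[(4-methoxybenzyl)oxy]-4-{[(4-methoxybenzyl)oxy]methyl}pent-4-en-2-yl]-1,4-dioxaspiro[4.4]nonane
Conditions: NaH, PMBCl, Bu4NI (cat.), DMF, 0 °C to rt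
Reagents that add atoms: 4-methoxybenzyl chloride, COc1ccc(CCl)cc1
Why: Williamson etherification gives the C1′ arm the same PMB ether as the C4 arm, so both can later be released in one operation.

Step 9
Reactants: 16 bis-PMB alkene
Product: 18 (4R)-4-[(7S)-1,4-dioxaspiro[4.4]nonan-7-yl]-1,5-bis[(4-methoxybenzyl)oxy]pentan-2-one, via vicinal diol 17 (not isolated)
Conditions: OsO4 (cat.), NaIO4, 2,6-lutidine, dioxane–H2O, rt
Reagents that add atoms: sodium periodate, [Na+].[O-]I(=O)(=O)=O; water, O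
Why: Lemieux–Johnson cleavage of the only alkene unmasks the C3 ketone under near-neutral conditions that spare the ketal and both PMB ethers.

Step 10
Reactants: 18 ketal ketone
Product: 21 (3aR,4R)-4,6-bis{[(4-methoxybenzyl)oxy]methyl}-3,3a,4,5-tetrahydropentalen-1(2H)-one, via diketone 19 (not isolated), via aldol adduct 20 (not isolated)
Conditions: 1 M HCl, THF, rt; then KOH, MeOH, 40 °C
Reagents that add atoms: water, O
Why: Ketal hydrolysis frees the 1,6-diketone, and intramolecular aldol condensation should close ring A because only attack of the C11 enolate on the alkoxy-activated C3 ketone can dehydrate, whereas the bridged aldol from C2 onto C10 is reversible and C1 and C12 carry no acidic hydrogen.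

Step 11
Reactants: 22 pent-4-enoic acid; 23 (4S)-4-benzyl-1,3-oxazolidin-2-one
Product: 25 (4S)-4-benzyl-3-(pent-4-enoyl)-1,3-oxazolidin-2-one, via mixed pivalic anhydride 24 (not isolated)
Conditions: t-BuCOCl, Et3N, THF, −20 °C; then LiCl, 23, rt
Reagents that add atoms: none
Why: Mixed-anhydride N-acylation attaches the auxiliary to the acid that supplies C6, C7, C15 and C16.

Step 12
Reactants: 25 (4S)-4-benzyl-3-(pent-4-enoyl)-1,3-oxazolidin-2-one; 26 tert-butyl bromoacetate
Product: 28 tert-butyl (3R)-3-{[(4S)-4-benzyl-2-oxo-1,3-oxazolidin-3-yl]carbonyl}hex-5-enoate, via sodium Z-enolate 27 (not isolated)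
Conditions: NaN(SiMe3)2, THF, −78 °C; then 26, −78 °C
Reagents that add atoms: none
Why: Evans alkylation with a reactive α-bromo ester (C8 and C9) occurs on the enolate face opposite the benzyl group of the (S)-auxiliary and sets C7.

Step 13
Reactants: 28 alkylated imide
Product: 29 tert-butyl (3R)-3-(hydroxymethyl)hex-5-enoate
Conditions: LiBH4, MeOH (1 equiv), THF, 0 °C
Reagents that add atoms: none
Why: LiBH4 reduces the activated imide carbonyl (C6) much faster than the tert-butyl ester, so the two carboxyl carbons are told apart in one chemoselective reduction.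

Step 14
Reactants: 29 tert-butyl (3R)-3-(hydroxymethyl)hex-5-enoate
Product: 30 tert-butyl (3R)-3-({[tert-butyl(dimethyl)silyl]oxy}methyl)hex-5-enoate
Conditions: TBSCl, imidazole, CH2Cl2, rt
Reagents that add atoms: tert-butyldimethylsilyl chloride, CC(C)(C)[Si](C)(C)Cl
Why: Prompt silylation of the C6 alcohol forestalls γ-lactonisation and installs a group that survives organometallic, amide-base and hydride steps.

Step 15
Reactants: 30 silyl ether ester
Product: 31 (3R)-3-({[tert-butyl(dimethyl)silyl]oxy}methyl)hex-5-en-1-ol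
Conditions: LiAlH4, Et2O, 0 °C
Reagents that add atoms: none
Why: Ester reduction by LiAlH4 gives the C9 alcohol and leaves the silyl ether and the alkene alone.

Step 16
Reactants: 31 C9 alcohol
Product: 32 tert-butyl{[(2R)-2-(2-iodoethyl)pent-4-en-1-yl]oxy}dimethylsilane
Conditions: I2, PPh3, imidazole, CH2Cl2, 0 °C
Reagents that add atoms: iodine, II
Why: Appel-type iodination of an unhindered primary alcohol gives the iodide needed for clean halogen–lithium exchange.

Step 17
Reactants: 32 iodide; 21 bicyclic enone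
Product: 35 C10 tertiary allylic alcohol (C9 chain on the H12 face; OH on the opposite face), via alkyllithium 33 (not isolated), via organocerium reagent 34 (not isolated)
Conditions: t-BuLi (2 equiv), Et2O–pentane, −78 °C; CeCl3, THF, −78 °C; then 21, −78 °C; aq NH4Cl
Reagents that add atoms: none
Why: Organocerium 1,2-addition should take the hindered, enolisable enone carbonyl without conjugate addition and from the convex face of the folded bicycle (the H12 face, away from C1, C13 and the C1′ arm), which puts the C10 oxygen on the concave face, while −78 °C keeps the hexenyllithium from cyclising onto its own alkene.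

Step 18
Reactants: 35 tertiary allylic alcohol
Product: 37 C16 aldehyde of the C10 carbinol, via triol 36 (not isolated)
Conditions: OsO4 (cat.), NaIO4, 2,6-lutidine, dioxane–H2O, 0 °C to rt
Reagents that add atoms: sodium periodate, [Na+].[O-]I(=O)(=O)=O; water, O
Why: In this Lemieux–Johnson cleavage the bulky OsO4 should take the monosubstituted alkene far faster than the tetrasubstituted C3=C11 alkene, so C16 appears as the aldehyde.

Step 19
Reactants: 37 hydroxy aldehyde
Product: 38 C10-hydroxy C16-carboxylic acid (seco acid)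
Conditions: NaClO2, NaH2PO4, 2-methylbut-2-ene, t-BuOH–H2O, rt
Reagents that add atoms: sodium chlorite, [Na+].[O-]Cl=O
Why: Pinnick oxidation is selective for the aldehyde, the scavenger protects C3=C11 from hypochlorous acid, and the buffer is too weakly acidic to ionise the carbinol.

Step 20
Reactants: 38 seco acid
Product: 40 seven-membered spirolactone with C15H2 (ring O on C10; carbonyl C16), via mixed aromatic anhydride 39 (not isolated)
Conditions: 2-methyl-6-nitrobenzoic anhydride, DMAP, CH2Cl2 (2 mM, slow addition), rt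
Reagents that add atoms: none
Why: Shiina lactonisation should work because the acid is unbranched at C15 and the chain is pre-folded by the substituents at C10 and C7, so acyl transfer from the acylpyridinium ion to the tertiary carbinol proceeds under basic, non-ionising conditions that leave C10 intact.

Step 21
Reactants: 40 spirolactone; 41 allyl iodide
Product: 43 α-allyl spirolactone (Claisen precursor; C15 epimers), via lithium enolate 42 (not isolated)
Conditions: LiN(iPr)2, THF, −78 °C; then 41, DMPU, −78 to −40 °C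
Reagents that add atoms: none
Why: Lactone enolate alkylation with a very reactive allylic iodide runs below the temperature at which the lithium enolate could rearrange, and either C15 epimer serves because the next step makes C15 planar.

Step 22
Reactants: 43 α-allyl spirolactone
Product: 46 tricyclic C16 carboxylic acid with rings A B C, via silyl ketene acetal 44 (not isolated), via trimethylsilyl ester 45 (not isolated)
Conditions: KN(SiMe3)2, Me3SiCl–Et3N, THF–toluene, −78 °C; then toluene, 90 °C; then 1 M HCl, THF, rt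
Reagents that add atoms: none
Why: KN(SiMe3)2 removes H15 and Me3SiCl traps the enolate on oxygen, giving a ketene acetal whose C15=C16 bond is endocyclic, so C7 lies cis to the ring oxygen whichever C15 epimer is used; on heating, C15=C16–O–C10–C11=C3 undergoes a concerted suprafacial [3,3] shift (Ireland–Claisen rearrangement), the closest known class being the rearrangement of alkenyl-substituted lactone silyl ketene acetals to cycloalkene carboxylic acids. Ring C (C3–C11–C10–C9–C8–C7–C15) is closed pericyclically, with C3–C15 forming while C10–O breaks, and not by an exo or endo nucleophilic attack, and the three-atom tether allows only a boat-shaped array. C3 is controlled by C10: the C10–O bond lies on the face opposite H12, so C15 is delivered to that face and the C4 arm is pushed to the H12 face. C15 is controlled by the fixed ketene acetal geometry together with the boat array, which leaves C16 cis to C2 and the allyl group cis to C4 on ring C. The step needs only facial selectivity, and this is secured because the tethered ketene acetal cannot reach the other face of C3=C11. The cost of joining two fully substituted carbons is offset by C–O cleavage to a silyl carboxylate and by the gain of the tetrasubstituted C10=C11 alkene.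

Step 23
Reactants: 46 tricyclic acid
Product: 47 C16 primary alcohol
Conditions: LiAlH4, THF, 0 to 40 °C
Reagents that add atoms: none
Why: LiAlH4 reduction is the reliable way to take a neopentyl carboxylic acid to the alcohol, and nothing else in 46 is reducible.

Step 24
Reactants: 47 C16 alcohol
Product: 48 C16 benzyl ether
Conditions: NaH, BnBr, Bu4NI (cat.), DMF, 0 °C to rt
Reagents that add atoms: benzyl bromide, BrCc1ccccc1
Why: Williamson benzylation gives C16 a group that survives borane, boron triflate, hydride, fluoride, DDQ and thiolate and can be removed once N5 is acylated.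

Step 25
Reactants: 48 benzyl ether
Product: 50 C19 primary alcohol, via B-alkyl-9-BBN adduct 49 (not isolated)
Conditions: 9-BBN, THF, rt; then NaOH, H2O2, 0 °C
Reagents that add atoms: hydrogen peroxide, OO
Why: Hydroboration–oxidation with the bulky 9-BBN is anti-Markovnikov and takes only the monosubstituted alkene, because the tetrasubstituted C10=C11 alkene is inert.

Step 26
Reactants: 50 C19 alcohol
Product: 51 C19 aldehyde
Conditions: Dess–Martin periodinane, NaHCO3, CH2Cl2, rt
Reagents that add atoms: none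
Why: Dess–Martin oxidation of the only free alcohol stops cleanly at the aldehyde under buffered conditions.

Step 27
Reactants: 51 C19 aldehyde; 52 (4S)-4-benzyl-3-propanoyl-1,3-oxazolidin-2-one
Product: 54 syn aldol adduct (C19 R; C20 S; C22 as imide carbonyl), via dibutylboron Z-enolate 53 (not isolated)
Conditions: 52, Bu2BOTf, Et3N, CH2Cl2, −78 to 0 °C; then 51, −78 to 0 °C; pH 7 buffer, MeOH, H2O2
Reagents that add atoms: none
Why: In the Evans syn aldol reaction the Z-boron enolate reacts through a closed chair transition state whose face is fixed by the (S)-auxiliary, which sets the C19 hydroxyl and the C20 methyl syn with the required absolute sense under pure reagent control.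

Step 28
Reactants: 54 aldol adduct
Product: 55 C19 TBS ether
Conditions: TBSOTf, 2,6-lutidine, CH2Cl2, 0 °C
Reagents that add atoms: tert-butyldimethylsilyl triflate, CC(C)(C)[Si](C)(C)OS(=O)(=O)C(F)(F)F
Why: Silylation with the triflate covers the hindered secondary alcohol, blocks retro-aldol cleavage and keeps C19 distinct from C16 until the last step.

Step 29
Reactants: 55 silylated imide
Product: 56 C22 primary alcohol
Conditions: LiBH4, MeOH (1 equiv), THF, 0 °C
Reagents that add atoms: none
Why: Reductive auxiliary removal delivers C22 directly at the alcohol level, so C20 is never next to an aldehyde and cannot epimerise.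

Step 30
Reactants: 56 C22 alcohol; 57 2-nitrobenzenesulfonamide
Product: 58 C22 N-Ns secondary sulfonamide (N5 installed)
Conditions: 57 (3 equiv), PPh3, DIAD, THF, 0 °C to rt
Reagents that add atoms: none
Why: Fukuyama–Mitsunobu alkylation of the acidic sulfonamide by the only free, primary alcohol brings in N5, and the excess of 57 suppresses double alkylation.

Step 31
Reactants: 58 sulfonamide
Product: 59 C6 primary alcohol
Conditions: HF·pyridine, pyridine, THF, 0 °C
Reagents that add atoms: none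
Why: Buffered fluoride desilylation removes a primary TBS ether much faster than the α-branched secondary one at C19.

Step 32
Reactants: 59 hydroxy sulfonamide
Product: 60 N-Ns nine-membered azacycle (N5–C6 bond; ring E without C4)
Conditions: PPh3, DIAD, toluene (2 mM), rt to 50 °C
Reagents that add atoms: none
Why: Intramolecular Fukuyama–Mitsunobu reaction is an established entry to eight- to ten-membered cyclic amines, and here the quaternary C15 and the branches at C7, C19 and C20 restrict the chain in favour of closure.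

Step 33
Reactants: 60 azacycle
Product: 61 C1′,C4-diol
Conditions: DDQ, CH2Cl2–pH 7 buffer, 0 °C
Reagents that add atoms: none
Why: Oxidative PMB cleavage releases both arms at once and leaves the less electron-rich benzyl ether, the silyl ether, the sulfonamide and the hindered alkene.

Step 34
Reactants: 61 diol
Product: 62 C1′,C4-dicarboxylic acid
Conditions: AZADO (cat.), NaOCl (cat.), NaClO2, MeCN–pH 6.8 phosphate buffer, rt
Reagents that add atoms: sodium chlorite, [Na+].[O-]Cl=O
Why: Nitroxyl/chlorite oxidation with the unhindered AZADO radical takes both primary alcohols, the neopentyl C4 one included, to the acids at near-neutral pH, so the transient C1′ aldehyde has no time to epimerise at C1.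

Step 35
Reactants: 62 diacid
Product: 63 dimethyl ester
Conditions: Me3SiCHN2, toluene–MeOH, 0 °C
Reagents that add atoms: (trimethylsilyl)diazomethane, C[Si](C)(C)C=[N+]=[N-]
Why: Diazoalkane esterification is insensitive to hindrance at C3 and base-free, and the fully substituted sulfonamide nitrogen can no longer be methylated.

Step 36
Reactants: 63 dimethyl ester
Product: 65 pentacyclic lactam (rings A to E; C16 OBn; C19 OTBS), via azonane amine 64 (not isolated)
Conditions: PhSH, Cs2CO3, MeCN, rt; then 2-hydroxypyridine (cat.), toluene, 100 °C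
Reagents that add atoms: none
Why: Fukuyama denosylation through a Meisenheimer adduct frees N5, which should lactamise only with the C4 ester because that closure is six-membered (ring D) while the C1′ ester is out of reach and no acetate is yet present to divert the amine.

Step 37
Reactants: 65 lactam
Product: 66 C16 primary alcohol
Conditions: H2 (1 atm), 10% Pd/C, EtOAc–EtOH, rt
Reagents that add atoms: none
Why: Hydrogenolysis removes the benzyl ether while the buried tetrasubstituted C10=C11 alkene should resist hydrogenation under these mild conditions.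

Step 38
Reactants: 66 C16 alcohol
Product: 67 C16 acetate
Conditions: Ac2O, pyridine, DMAP (cat.), CH2Cl2, rt
Reagents that add atoms: acetic anhydride, CC(=O)OC(C)=O
Why: DMAP-catalysed acetylation meets a single free hydroxyl group, so no selectivity between C16 and C19 is required.

Step 39
Reactants: 67 acetate
Product: 68 CNP0296366.1 (target)
Conditions: HF·pyridine, THF, rt
Reagents that add atoms: none
Why: Acidic fluoride desilylation frees the C19 alcohol without touching the acetate, methyl ester, lactam or alkene.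

Compound list
1 | 4-methoxybenzyl alcohol | COc1ccc(CO)cc1 | starting material
2 | 3-bromo-2-(bromomethyl)prop-1-ene | C=C(CBr)CBr | starting material
3 | 1-({[2-(bromomethyl)prop-2-en-1-yl]oxy}methyl)-4-methoxybenzene | C=C(CBr)COCc1ccc(OC)cc1 | intermediate
4 | cyclopent-2-en-1-one | O=C1C=CCC1 | starting material
5 | dimethyl malonate | COC(=O)CC(=O)OC | starting material
6 | dimethyl 2-[(1S)-3-oxocyclopentyl]propanedioate | O=C1C[C@@H](C(C(=O)OC)C(=O)OC)CC1 | intermediate
7 | 2-[(1S)-3-oxocyclopentyl]propanedioic acid | O=C1C[C@@H](C(C(=O)O)C(=O)O)CC1 | intermediate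
8 | [(1S)-3-oxocyclopentyl]acetic acid | O=C1C[C@@H](CC(=O)O)CC1 | intermediate
9 | (4R)-4-benzyl-1,3-oxazolidin-2-one | O=C1N[C@H](Cc2ccccc2)CO1 | starting material
10 | mixed anhydride of 8 and pivalic acid | O=C1C[C@@H](CC(=O)OC(=O)C(C)(C)C)CC1 | intermediate
11 | (4R)-4-benzyl-3-{[(1S)-3-oxocyclopentyl]acetyl}-1,3-oxazolidin-2-one | O=C1C[C@@H](CC(=O)N2[C@H](Cc3ccccc3)COC2=O)CC1 | intermediate
12 | (4R)-4-benzyl-3-{[(7S)-1,4-dioxaspiro[4.4]nonan-7-yl]acetyl}-1,3-oxazolidin-2-one | O=C(C[C@H]1CCC2(C1)OCCO2)N3[C@H](Cc4ccccc4)COC3=O | intermediate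
13 | sodium Z-enolate of 12 | [Na+].[O-]/C(=C\[C@H]1CCC2(C1)OCCO2)N3[C@H](Cc4ccccc4)COC3=O | intermediate
14 | (4R)-4-benzyl-3-[(2R)-2-[(7S)-1,4-dioxaspiro[4.4]nonan-7-yl]-4-{[(4-methoxybenzyl)oxy]methyl}pent-4-enoyl]-1,3-oxazolidin-2-one | O=C([C@H](CC(=C)COCc5ccc(OC)cc5)[C@H]1CCC2(C1)OCCO2)N3[C@H](Cc4ccccc4)COC3=O | intermediate
15 | (2R)-2-[(7S)-1,4-dioxaspiro[4.4]nonan-7-yl]-4-{[(4-methoxybenzyl)oxy]methyl}pent-4-en-1-ol | OC[C@H](CC(=C)COCc5ccc(OC)cc5)[C@H]1CCC2(C1)OCCO2 | intermediate
16 | (7S)-7-[(2R)-1-[(4-methoxybenzyl)oxy]-4-{[(4-methoxybenzyl)oxy]methyl}pent-4-en-2-yl]-1,4-dioxaspiro[4.4]nonane | COc6ccc(COC[C@H](CC(=C)COCc5ccc(OC)cc5)[C@H]1CCC2(C1)OCCO2)cc6 | intermediate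
17 | vicinal diol from 16 (C3 epimers) | COc6ccc(COC[C@H](CC(O)(CO)COCc5ccc(OC)cc5)[C@H]1CCC2(C1)OCCO2)cc6 | intermediate
18 | (4R)-4-[(7S)-1,4-dioxaspiro[4.4]nonan-7-yl]-1,5-bis[(4-methoxybenzyl)oxy]pentan-2-one | COc6ccc(COC[C@H](CC(=O)COCc5ccc(OC)cc5)[C@H]1CCC2(C1)OCCO2)cc6 | intermediate
19 | (4R)-1,5-bis[(4-methoxybenzyl)oxy]-4-[(1S)-3-oxocyclopentyl]pentan-2-one | COc6ccc(COC[C@H](CC(=O)COCc5ccc(OC)cc5)[C@H]1CCC(=O)C1)cc6 | intermediate
20 | bicyclic aldol adduct (C3 hydroxy ketone; C3 and C11 undefined) | COc6ccc(COC[C@@H]1CC(O)(COCc5ccc(OC)cc5)C2[C@@H]1CCC2=O)cc6 | intermediate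
21 | (3aR,4R)-4,6-bis{[(4-methoxybenzyl)oxy]methyl}-3,3a,4,5-tetrahydropentalen-1(2H)-one (H1 and H12 cis) | COc6ccc(COC[C@@H]1CC(COCc5ccc(OC)cc5)=C2[C@@H]1CCC2=O)cc6 | intermediate
22 | pent-4-enoic acid | C=CCCC(=O)O | starting material
23 | (4S)-4-benzyl-1,3-oxazolidin-2-one | O=C1N[C@@H](Cc2ccccc2)CO1 | starting material
24 | mixed anhydride of 22 and pivalic acid | C=CCCC(=O)OC(=O)C(C)(C)C | intermediate
25 | (4S)-4-benzyl-3-(pent-4-enoyl)-1,3-oxazolidin-2-one | C=CCCC(=O)N1[C@@H](Cc2ccccc2)COC1=O | intermediate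
26 | tert-butyl bromoacetate | BrCC(=O)OC(C)(C)C | starting material
27 | sodium Z-enolate of 25 | [Na+].[O-]/C(=C\CC=C)N1[C@@H](Cc2ccccc2)COC1=O | intermediate
28 | tert-butyl (3R)-3-{[(4S)-4-benzyl-2-oxo-1,3-oxazolidin-3-yl]carbonyl}hex-5-enoate | C=CC[C@H](CC(=O)OC(C)(C)C)C(=O)N1[C@@H](Cc2ccccc2)COC1=O | intermediate
29 | tert-butyl (3R)-3-(hydroxymethyl)hex-5-enoate | C=CC[C@H](CC(=O)OC(C)(C)C)CO | intermediate
30 | tert-butyl (3R)-3-({[tert-butyl(dimethyl)silyl]oxy}methyl)hex-5-enoate | C=CC[C@H](CC(=O)OC(C)(C)C)CO[Si](C)(C)C(C)(C)C | intermediate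
31 | (3R)-3-({[tert-butyl(dimethyl)silyl]oxy}methyl)hex-5-en-1-ol | C=CC[C@H](CCO)CO[Si](C)(C)C(C)(C)C | intermediate
32 | tert-butyl{[(2R)-2-(2-iodoethyl)pent-4-en-1-yl]oxy}dimethylsilane | C=CC[C@H](CCI)CO[Si](C)(C)C(C)(C)C | intermediate
33 | alkyllithium from 32 | C=CC[C@H](CC[Li])CO[Si](C)(C)C(C)(C)C | intermediate
34 | alkylcerium dichloride from 33 | C=CC[C@H](CC[Ce](Cl)Cl)CO[Si](C)(C)C(C)(C)C | intermediate
35 | C10 tertiary allylic alcohol: C9–C8–C7(CH2OTBS)–C15–C16=CH2 chain on the H12 face, OH on the opposite face | COc6ccc(COC[C@@H]1CC(COCc5ccc(OC)cc5)=C2[C@@H]1CC[C@]2(O)CC[C@H](CO[Si](C)(C)C(C)(C)C)CC=C)cc6 | intermediate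
36 | triol from dihydroxylation of the terminal alkene of 35 (C16 epimers) | COc6ccc(COC[C@@H]1CC(COCc5ccc(OC)cc5)=C2[C@@H]1CC[C@]2(O)CC[C@H](CO[Si](C)(C)C(C)(C)C)CC(O)CO)cc6 | intermediate
37 | C16 aldehyde of the C10 carbinol | COc6ccc(COC[C@@H]1CC(COCc5ccc(OC)cc5)=C2[C@@H]1CC[C@]2(O)CC[C@H](CO[Si](C)(C)C(C)(C)C)CC=O)cc6 | intermediate
38 | C10-hydroxy C16-carboxylic acid (seco acid) | COc6ccc(COC[C@@H]1CC(COCc5ccc(OC)cc5)=C2[C@@H]1CC[C@]2(O)CC[C@H](CO[Si](C)(C)C(C)(C)C)CC(=O)O)cc6 | intermediate
39 | mixed anhydride of 38 and 2-methyl-6-nitrobenzoic acid | COc6ccc(COC[C@@H]1CC(COCc5ccc(OC)cc5)=C2[C@@H]1CC[C@]2(O)CC[C@H](CO[Si](C)(C)C(C)(C)C)CC(=O)OC(=O)c3c(C)cccc3[N+](=O)[O-])cc6 | intermediate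
40 | seven-membered spirolactone, C15H2 (ring O on C10 anti to H12, carbonyl C16) | COc6ccc(COC[C@@H]1CC(COCc5ccc(OC)cc5)=C2[C@@H]1CC[C@@]23OC(=O)C[C@@H](CO[Si](C)(C)C(C)(C)C)CC3)cc6 | intermediate
41 | allyl iodide | C=CCI | starting material
42 | lithium enolate of 40 | [Li+].COc6ccc(COC[C@@H]1CC(COCc5ccc(OC)cc5)=C2[C@@H]1CC[C@@]23OC([O-])=C[C@@H](CO[Si](C)(C)C(C)(C)C)CC3)cc6 | intermediate
43 | α-allyl spirolactone, Claisen precursor (C15 epimer mixture, C15 left open) | COc6ccc(COC[C@@H]1CC(COCc5ccc(OC)cc5)=C2[C@@H]1CC[C@@]23OC(=O)C(CC=C)[C@@H](CO[Si](C)(C)C(C)(C)C)CC3)cc6 | intermediate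
44 | ring-locked trimethylsilyl ketene acetal of 43 | COc6ccc(COC[C@@H]1CC(COCc5ccc(OC)cc5)=C2[C@@H]1CC[C@@]23OC(O[Si](C)(C)C)=C(CC=C)[C@@H](CO[Si](C)(C)C(C)(C)C)CC3)cc6 | intermediate
45 | trimethylsilyl ester of 46 | COc6ccc(COC[C@@H]1C[C@]2(COCc5ccc(OC)cc5)[C@@](C(=O)O[Si](C)(C)C)(CC=C)[C@@H](CO[Si](C)(C)C(C)(C)C)CCC3=C2[C@@H]1CC3)cc6 | intermediate
46 | tricyclic C16 acid (rings A, B, C; C15 on C3 anti to H12; C16 cis to C2, allyl cis to C4 and C6 on ring C) | COc6ccc(COC[C@@H]1C[C@]2(COCc5ccc(OC)cc5)[C@@](C(=O)O)(CC=C)[C@@H](CO[Si](C)(C)C(C)(C)C)CCC3=C2[C@@H]1CC3)cc6 | intermediate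
47 | C16 primary alcohol | COc6ccc(COC[C@@H]1C[C@]2(COCc5ccc(OC)cc5)[C@@](CO)(CC=C)[C@@H](CO[Si](C)(C)C(C)(C)C)CCC3=C2[C@@H]1CC3)cc6 | intermediate
48 | C16 benzyl ether | COc6ccc(COC[C@@H]1C[C@]2(COCc5ccc(OC)cc5)[C@@](COCc4ccccc4)(CC=C)[C@@H](CO[Si](C)(C)C(C)(C)C)CCC3=C2[C@@H]1CC3)cc6 | intermediate
49 | B-(C19)-alkyl-9-BBN adduct of 48 | COc6ccc(COC[C@@H]1C[C@]2(COCc5ccc(OC)cc5)[C@@](COCc4ccccc4)(CCCB7C8CCCC7CCC8)[C@@H](CO[Si](C)(C)C(C)(C)C)CCC3=C2[C@@H]1CC3)cc6 | intermediate
50 | C19 primary alcohol | COc6ccc(COC[C@@H]1C[C@]2(COCc5ccc(OC)cc5)[C@@](COCc4ccccc4)(CCCO)[C@@H](CO[Si](C)(C)C(C)(C)C)CCC3=C2[C@@H]1CC3)cc6 | intermediate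
51 | C19 aldehyde | COc6ccc(COC[C@@H]1C[C@]2(COCc5ccc(OC)cc5)[C@@](COCc4ccccc4)(CCC=O)[C@@H](CO[Si](C)(C)C(C)(C)C)CCC3=C2[C@@H]1CC3)cc6 | intermediate
52 | (4S)-4-benzyl-3-propanoyl-1,3-oxazolidin-2-one | CCC(=O)N1[C@@H](Cc2ccccc2)COC1=O | starting material
53 | dibutylboron Z-enolate of 52 | C/C=C(\OB(CCCC)CCCC)N1[C@@H](Cc2ccccc2)COC1=O | intermediate
54 | syn aldol adduct (C19 R, C20 S) | COc6ccc(COC[C@@H]1C[C@]2(COCc5ccc(OC)cc5)[C@@](COCc4ccccc4)(CC[C@@H](O)[C@H](C)C(=O)N7[C@@H](Cc8ccccc8)COC7=O)[C@@H](CO[Si](C)(C)C(C)(C)C)CCC3=C2[C@@H]1CC3)cc6 | intermediate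
55 | C19 TBS ether of 54 | COc6ccc(COC[C@@H]1C[C@]2(COCc5ccc(OC)cc5)[C@@](COCc4ccccc4)(CC[C@@H](O[Si](C)(C)C(C)(C)C)[C@H](C)C(=O)N7[C@@H](Cc8ccccc8)COC7=O)[C@@H](CO[Si](C)(C)C(C)(C)C)CCC3=C2[C@@H]1CC3)cc6 | intermediate
56 | C22 primary alcohol | COc6ccc(COC[C@@H]1C[C@]2(COCc5ccc(OC)cc5)[C@@](COCc4ccccc4)(CC[C@@H](O[Si](C)(C)C(C)(C)C)[C@H](C)CO)[C@@H](CO[Si](C)(C)C(C)(C)C)CCC3=C2[C@@H]1CC3)cc6 | intermediate
57 | 2-nitrobenzenesulfonamide | NS(=O)(=O)c1ccccc1[N+](=O)[O-] | starting material
58 | C22 N-Ns sulfonamide | COc6ccc(COC[C@@H]1C[C@]2(COCc5ccc(OC)cc5)[C@@](COCc4ccccc4)(CC[C@@H](O[Si](C)(C)C(C)(C)C)[C@H](C)CNS(=O)(=O)c7ccccc7[N+](=O)[O-])[C@@H](CO[Si](C)(C)C(C)(C)C)CCC3=C2[C@@H]1CC3)cc6 | intermediate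
59 | C6 alcohol of 58 | COc6ccc(COC[C@@H]1C[C@]2(COCc5ccc(OC)cc5)[C@@](COCc4ccccc4)(CC[C@@H](O[Si](C)(C)C(C)(C)C)[C@H](C)CNS(=O)(=O)c7ccccc7[N+](=O)[O-])[C@@H](CO)CCC3=C2[C@@H]1CC3)cc6 | intermediate
60 | N-Ns nine-membered azacycle (N5 bonded to C6 and C22) | COc6ccc(COC[C@@H]1C[C@]2(COCc5ccc(OC)cc5)[C@@]7(COCc4ccccc4)CC[C@@H](O[Si](C)(C)C(C)(C)C)[C@H](C)CN(S(=O)(=O)c8ccccc8[N+](=O)[O-])C[C@H]7CCC3=C2[C@@H]1CC3)cc6 | intermediate
61 | C1′,C4-diol | OC[C@@H]1C[C@]2(CO)[C@@]7(COCc4ccccc4)CC[C@@H](O[Si](C)(C)C(C)(C)C)[C@H](C)CN(S(=O)(=O)c8ccccc8[N+](=O)[O-])C[C@H]7CCC3=C2[C@@H]1CC3 | intermediate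
62 | C1′,C4-dicarboxylic acid | OC(=O)[C@@H]1C[C@]2(C(=O)O)[C@@]7(COCc4ccccc4)CC[C@@H](O[Si](C)(C)C(C)(C)C)[C@H](C)CN(S(=O)(=O)c8ccccc8[N+](=O)[O-])C[C@H]7CCC3=C2[C@@H]1CC3 | intermediate
63 | dimethyl ester of 62 | COC(=O)[C@@H]1C[C@]2(C(=O)OC)[C@@]7(COCc4ccccc4)CC[C@@H](O[Si](C)(C)C(C)(C)C)[C@H](C)CN(S(=O)(=O)c8ccccc8[N+](=O)[O-])C[C@H]7CCC3=C2[C@@H]1CC3 | intermediate
64 | free nine-membered secondary amine | COC(=O)[C@@H]1C[C@]2(C(=O)OC)[C@@]7(COCc4ccccc4)CC[C@@H](O[Si](C)(C)C(C)(C)C)[C@H](C)CNC[C@H]7CCC3=C2[C@@H]1CC3 | intermediate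
65 | pentacyclic lactam, C16 OBn, C19 OTBS | COC(=O)[C@@H]1C[C@@]23C(=O)N4C[C@@H](CCC5=C2[C@@H]1CC5)[C@]3(COCc6ccccc6)CC[C@@H](O[Si](C)(C)C(C)(C)C)[C@H](C)C4 | intermediate
66 | pentacyclic lactam, C16 OH, C19 OTBS | COC(=O)[C@@H]1C[C@@]23C(=O)N4C[C@@H](CCC5=C2[C@@H]1CC5)[C@]3(CO)CC[C@@H](O[Si](C)(C)C(C)(C)C)[C@H](C)C4 | intermediate
67 | pentacyclic lactam, C16 OAc, C19 OTBS | COC(=O)[C@@H]1C[C@@]23C(=O)N4C[C@@H](CCC5=C2[C@@H]1CC5)[C@]3(COC(C)=O)CC[C@@H](O[Si](C)(C)C(C)(C)C)[C@H](C)C4 | intermediate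
68 | CNP0296366.1 | COC(=O)[C@@H]1C[C@@]23C(=O)N4C[C@@H](CCC5=C2[C@@H]1CC5)[C@]3(COC(C)=O)CC[C@@H](O)[C@H](C)C4 | target

Total step count: 39.
Longest linear sequence: 32 steps (steps 2–10, then 17–39).

Steps most likely to fail

1. **Step 22.** The crowded boat array on the concave face may react more slowly than the tertiary allylic C10–O bond ionises. That would lead to elimination to a diene acid, or the ketene acetal may simply revert on heating.

2. **Step 20.** Acyl transfer to the tertiary allylic carbinol may be too slow, so intermolecular acylation (oligomers) or loss of the carbinol by ionisation takes over.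
 - The fallback activates the oxygen rather than the acyl group and sets out from 38.
 - EDC·HCl and C6F5OH give the storable pentafluorophenyl ester F1, towards which the neutral tertiary alcohol is inert.
 - Slow addition of F1 to KN(SiMe3)2 in dilute THF at −78 to 0 °C turns the carbinol into its potassium alkoxide.
 - The alkoxide displaces pentafluorophenoxide irreversibly and closes the ring, coming back at 40.

3. **Step 32.** Medium-ring strain and the β-branched C6 may slow the substitution, so intermolecular alkylation or capture of the activated alcohol by the hydrazide competes.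
 - The fallback makes the N5–C6 bond by reductive amination and sets out from 59.
 - Dess–Martin periodinane gives the C6 aldehyde F2.
 - PhSH and K2CO3 in MeCN remove the Ns group to give the amino aldehyde F3, which condenses reversibly under dilution to the nine-membered cyclic imine F4.
 - NaBH(OAc)3 added to the same flask reduces F4 to the cyclic secondary amine F5.
 - 2-Nitrobenzenesulfonyl chloride and Et3N then return 60.

Further compounds
F1 | step 20 | pentafluorophenyl ester of 38 | COc6ccc(COC[C@@H]1CC(COCc5ccc(OC)cc5)=C2[C@@H]1CC[C@]2(O)CC[C@H](CO[Si](C)(C)C(C)(C)C)CC(=O)Oc3c(F)c(F)c(F)c(F)c3F)cc6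
F2 | step 32 | C6 aldehyde of 59 | COc6ccc(COC[C@@H]1C[C@]2(COCc5ccc(OC)cc5)[C@@](COCc4ccccc4)(CC[C@@H](O[Si](C)(C)C(C)(C)C)[C@H](C)CNS(=O)(=O)c7ccccc7[N+](=O)[O-])[C@@H](C=O)CCC3=C2[C@@H]1CC3)cc6
F3 | step 32 | C22 amino C6 aldehyde | COc6ccc(COC[C@@H]1C[C@]2(COCc5ccc(OC)cc5)[C@@](COCc4ccccc4)(CC[C@@H](O[Si](C)(C)C(C)(C)C)[C@H](C)CN)[C@@H](C=O)CCC3=C2[C@@H]1CC3)cc6
F4 | step 32 | nine-membered cyclic imine (N5=C6) | COc6ccc(COC[C@@H]1C[C@]2(COCc5ccc(OC)cc5)[C@@]7(COCc4ccccc4)CC[C@@H](O[Si](C)(C)C(C)(C)C)[C@H](C)CN=C[C@H]7CCC3=C2[C@@H]1CC3)cc6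
F5 | step 32 | nine-membered cyclic secondary amine with both PMB arms | COc6ccc(COC[C@@H]1C[C@]2(COCc5ccc(OC)cc5)[C@@]7(COCc4ccccc4)CC[C@@H](O[Si](C)(C)C(C)(C)C)[C@H](C)CNC[C@H]7CCC3=C2[C@@H]1CC3)cc6
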